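**Retrosynthetic overview**
1. Target ⇐ conjugate borylation/oxidation (1β-OH) of a ring-A 1-en-3-one ⇐ one-pot acylketene acylation / tethered Michael–aldol-condensation bicycloannulation (lactone and ring A; C4–C5 and C1–C2 bonds) of a 10-hydroxy-10-formyl ring-B enoate.
2. That carbinol ⇐ vinylogous formylation/hydroxylation at C10 of the C5=C6 enoate ⇐ carbonylation of a C6 enol triflate; 12α-oxygen by ketone reduction then Mitsunobu inversion; H-9 by copper hydride 1,4-reduction.
3. BCD tricycle ⇐ gold-catalysed Conia-ene closure of ring D on a propargyl-substituted bicyclic enedione ⇐ amino-acid-catalysed asymmetric aldol cyclodehydration of an achiral triketone (sets C8) ⇐ cyclopentane-1,3-dione, propargyl bromide, methyl vinyl ketone.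
4. Ring order: B (from the dione) → C (organocatalytic aldol) → D (Conia-ene) → lactone and A (bicycloannulation).

Assumption: the SMILES is read literally with gibberellane numbering (ring A C1–C5/C10, ring B C5/C6/C8/C9/C10, ring C C8/C9/C11–C14, ring D C8/C13–C16, C7 on C6, C17 on C16, C18/C19 on C4); α is the face of the lactone oxygen on C10, which also carries H-9, C14 and the 12-OH, and β is the face of C15, C11, C7 and the 1-OH, so rings B/C are trans-fused.

Naming note: "BCD tricycle" means atoms C5, C6, C8–C17 of the target: cyclopentane ring B fused at C8–C9 to the bicyclo[3.2.1]octane of rings C and D, with the exocyclic C16=C17 methylene.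

Step 1
Reactants: 1 cyclopentane-1,3-dione; 2 propargyl bromide
Product: 3 2-(prop-2-yn-1-yl)cyclopentane-1,3-dione
Conditions: NaOH (1 equiv), H2O, 0 → 60 °C
Reagents that add atoms: none
Why: C-alkylation of the 1,3-dione enolate in water (SN2 on the propargylic bromide); no stereocentre is formed.

Step 2
Reactants: 3 2-(prop-2-yn-1-yl)cyclopentane-1,3-dione; 4 methyl vinyl ketone
Product: 5 2-(3-oxobutyl)-2-(prop-2-yn-1-yl)cyclopentane-1,3-dione
Conditions: AcOH (cat.), H2O, 75 °C
Reagents that add atoms: none
Why: Michael addition of the enolised 2-substituted 1,3-dione to the enone builds the quaternary, still prochiral carbon that becomes C8.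

Step 3
Reactants: 5 2-(3-oxobutyl)-2-(prop-2-yn-1-yl)cyclopentane-1,3-dione
Product: 7 (7aR)-7a-propargyl bicyclic enedione, via cis-fused ketol 6 (not isolated)
Conditions: L-phenylalanine (0.3 equiv), (1S)-(+)-10-camphorsulfonic acid (0.15 equiv), DMF, 30 → 70 °C
Reagents that add atoms: none
Why: Hajos–Parrish–Eder–Sauer–Wiechert reaction: the L-amino acid enamine of the side-chain ketone attacks one of the two enantiotopic ring carbonyls through a carboxylic-acid-hydrogen-bonded chair transition state and the ketol dehydrates, setting C8 in the same spatial sense as the (S)-Hajos–Parrish ketone.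

Step 4
Reactants: 7 (7aR)-7a-propargyl bicyclic enedione
Product: 8 bis(tert-butyldimethylsilyl) enol ether
Conditions: LiN(SiMe3)2 (2.4 equiv), THF, −78 °C; t-BuMe2SiCl, DMPU, −78 → 0 °C
Reagents that add atoms: tert-butyldimethylsilyl chloride, CC(C)(C)[Si](C)(C)Cl
Why: Kinetic enolisation and O-silylation at C5 (saturated ketone; C8 is quaternary) and at C13 (α′ of the enone, cross-conjugated dienolate); ketone deprotonation by the silazide at −78 °C is much faster than removal of the alkyne hydrogen.

Step 5
Reactants: 8 bis(tert-butyldimethylsilyl) enol ether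
Product: 10 BCD tricyclic enedione, via tricyclic silyl enol ether 9 (not isolated)
Conditions: Ph3PAuCl (5 mol%), AgBF4 (5 mol%), CH2Cl2–MeOH 10:1, rt; then 1 M HCl, THF, 0 °C
Reagents that add atoms: none
Why: Conia-ene-type 5-exo-dig carbocyclisation: the cationic gold complex activates the alkyne, the dienol ether carbon C13 attacks the internal alkyne carbon (the bridge can only close on the face that carries the propargyl group, which fixes C13), and methanol removes the silyl group and protonates the vinyl gold to give the exocyclic methylene; dilute acid then hydrolyses the C6 enol ether.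

Step 6
Reactants: 10 BCD tricyclic enedione
Product: 11 C6 enol triflate
Conditions: KN(SiMe3)2 (1.05 equiv), THF, −78 °C; PhNTf2, −78 → −20 °C
Reagents that add atoms: N-phenylbis(trifluoromethanesulfonimide), O=S(=O)(N(c1ccccc1)S(=O)(=O)C(F)(F)F)C(F)(F)F
Why: Regiodefined enolate triflation: only the C5 hydrogens are α to a carbonyl and kinetically available, since the enone α′ carbon C13 is now a bridgehead and C11 is vinylic.

Step 7
Reactants: 11 C6 enol triflate
Product: 12 9α-H 12-ketone
Conditions: [(Ph3P)CuH]6 (0.5 equiv), H2O (3 equiv), toluene, rt; aq. NH4Cl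
Reagents that add atoms: none
Why: Conjugate reduction with Stryker's copper hydride [(Ph3P)CuH]6: hydride reaches C9 only from the face next to the one-carbon bridge C14, opposite the C15–C16 bridge, so H-9 ends anti to C15 (trans-fused rings B/C); the enol triflate and the exocyclic alkene do not react.

Step 8
Reactants: 12 9α-H 12-ketone
Product: 13 12β-alcohol
Conditions: NaBH4, MeOH–THF, −40 °C
Reagents that add atoms: none
Why: Ketone reduction: hydride attacks C12 from the open face next to C14 (axial attack, anti to the two-carbon bridge), giving the equatorial 12β-alcohol, which is the epimer needed for clean inversion in step 10.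

Step 9
Reactants: 13 12β-alcohol; 14 carbon monoxide
Product: 15 12β-hydroxy enoate
Conditions: CO (1 atm), Pd(OAc)2 (5 mol%), dppp (6 mol%), Et3N, Me3SiCH2CH2OH, DMF, 60 °C
Reagents that add atoms: 2-(trimethylsilyl)ethanol, C[Si](C)(C)CCO
Why: Palladium-catalysed alkoxycarbonylation of the enol triflate (oxidative addition, CO insertion, alcoholysis) installs C7 as the C5=C6 enoate; the silylethyl ester is chosen because fluoride later removes it at silicon, away from the hindered acyl carbon.

Step 10
Reactants: 15 12β-hydroxy enoate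
Product: 17 12α-hydroxy enoate, via 12α-(4-nitrobenzoate) 16 (not isolated)
Conditions: 4-O2NC6H4CO2H, PPh3, DIAD, THF, 0 °C → rt; then K2CO3 (0.3 equiv), MeOH, 0 °C → rt
Reagents that add atoms: 4-nitrobenzoic acid, O=C(O)c1ccc(cc1)[N+](=O)[O-]
Why: Mitsunobu reaction: SN2 displacement of the equatorial oxyphosphonium group by the carboxylate from the open axial side inverts C12 (an equatorial leaving group has no antiperiplanar hydrogen for E2), and base-catalysed methanolysis frees the axial 12α-alcohol.

Step 11
Reactants: 17 12α-hydroxy enoate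
Product: 18 12α-triethylsilyl ether
Conditions: Et3SiOTf, 2,6-lutidine, CH2Cl2, −78 °C
Reagents that add atoms: triethylsilyl trifluoromethanesulfonate, CC[Si](CC)(CC)OS(=O)(=O)C(F)(F)F
Why: Silylation of the hindered axial alcohol with the silyl triflate protects O-12 through the strong-base and acylation steps and is later removed by the same fluoride that cleaves the ester.

Step 12
Reactants: 18 12α-triethylsilyl ether; 19 2,2,2-trifluoroethyl formate
Product: 21 10α-hydroxy-10β-formyl enoate, via 10-hydroxymethylene enoate 20 (not isolated)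
Conditions: LiN(i-Pr)2 (2.2 equiv), THF–DMPU, −78 °C; HCO2CH2CF3, −78 → −30 °C; then 2-(phenylsulfonyl)-3-phenyloxaziridine, −78 → −20 °C; aq. NH4Cl
Reagents that add atoms: 2-(phenylsulfonyl)-3-phenyloxaziridine, O=S(=O)(N1OC1c1ccccc1)c1ccccc1
Why: Vinylogous Claisen formylation then Davis enolate hydroxylation: γ-deprotonation gives the ester dienolate, formyl transfer is reversible at the neopentylic α-carbon C6 and funnels to C10 where the product is held as its stabilised enolate, and the oxaziridine then delivers oxygen to C10 from the α face (anti to C11 and the C15 bridge), setting C10 with O α and C1 β.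

Step 13
Reactants: 21 10α-hydroxy-10β-formyl enoate; 22 2,2,5,6-tetramethyl-4H-1,3-dioxin-4-one
Product: 26 protected ring-A enone lactone, via acetoacetate ester 23 (not isolated), via Michael adduct 24 (not isolated), via ketol 25 (not isolated)
Conditions: 22 (1.3 equiv), toluene, 110 °C, 1 h; evaporate; KOt-Bu (0.5 equiv), t-BuOH–THF 1:4, 0 → 40 °C
Reagents that add atoms: none
Why: Proposed new method: one-pot acylketene O-acylation / tethered Michael–aldol-condensation bicycloannulation, in which thermolysis of 22 gives acetyl(methyl)ketene that acylates the hindered tertiary alcohol, and catalytic butoxide then forms the β-keto ester enolate, which is held on the α face by the C10–O tether and adds 5-exo-trig to C5 of the enoate (closing the lactone and fixing C5); the Michael step is reversible, so only the C4 epimer whose acetyl group points to the formyl group is drained by the intramolecular aldol condensation that closes ring A, while C6 equilibrates under the same base to the ester trans to C4; the closest known reaction types are the Robinson annulation and the base-mediated Michael–aldol closure of carbinol-tethered propionates, but a 2-methylacetoacetate tether acting as a 1,3-bis-nucleophile toward a carbinol flanked by an enoate and a formyl group has not been shown.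

Step 14
Reactants: 26 protected ring-A enone lactone
Product: 27 enone hydroxy acid
Conditions: Bu4NF (5 equiv), THF, 0 °C → rt; 0.5 M HCl to pH 3, 0 °C
Reagents that add atoms: none
Why: Fluoride-mediated desilylation: attack at silicon cleaves the triethylsilyl ether and fragments the 2-(trimethylsilyl)ethyl ester (β-elimination to ethene) without attack at the hindered C7 carbonyl, and the non-enolisable enone lactone tolerates the basic fluoride.

Step 15
Reactants: 27 enone hydroxy acid
Product: 29 CNP0259985.3 (target), via 1β-boronate 28 (not isolated)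
Conditions: CuCl (10 mol%), 1,2-bis(diphenylphosphino)benzene (10 mol%), NaOt-Bu (1.2 equiv), B2pin2 (1.3 equiv), MeOH (4 equiv), THF, 0 °C → rt; then NaBO3·4H2O, THF–H2O, 0 °C → rt; 0.5 M HCl to pH 4, 0 °C
Reagents that add atoms: bis(pinacolato)diboron (boron of 28 only), CC1(C)OB(OC1(C)C)B1OC(C)(C)C(C)(C)O1; sodium perborate (oxygen on C1), [Na+].[Na+].O[B-]1(O)OO[B-](O)(O)OO1
Why: Copper-catalysed conjugate borylation then oxidation: the boryl copper species adds to C1 of the enone from the face of the one-atom bridge C5, anti to the lactone bridge, and perborate oxidation with retention gives the 1β-alcohol under conditions too mild for retro-aldol or dehydration; the unactivated exocyclic alkene stays.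

**Compound list**
1 | cyclopentane-1,3-dione | O=C1CCC(=O)C1 | starting material
2 | propargyl bromide (3-bromoprop-1-yne) | C#CCBr | starting material
3 | 2-(prop-2-yn-1-yl)cyclopentane-1,3-dione | C#CCC1C(=O)CCC1=O | intermediate
4 | methyl vinyl ketone (but-3-en-2-one) | C=CC(C)=O | starting material
5 | 2-(3-oxobutyl)-2-(prop-2-yn-1-yl)cyclopentane-1,3-dione (achiral triketone) | C#CCC1(CCC(C)=O)C(=O)CCC1=O | intermediate
6 | (3aS,7aR)-3a-hydroxy-7a-(prop-2-yn-1-yl)hexahydro-1H-indene-1,5(4H)-dione, cis-fused ketol (OH cis to propargyl) | C#CC[C@]23CCC(=O)C[C@@]2(O)CCC3=O | intermediate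
7 | (7aR)-7a-(prop-2-yn-1-yl)-2,3,7,7a-tetrahydro-1H-indene-1,5(6H)-dione (C7a becomes C8) | C#CC[C@]23CCC(=O)C=C2CCC3=O | intermediate
8 | (7aR)-1,5-bis(tert-butyldimethylsilyloxy)-7a-(prop-2-yn-1-yl)-7,7a-dihydro-3H-indene (C5=C6 enol ether and C13=C12–C11=C9 dienol ether in target numbering) | C#CC[C@]23CC=C(O[Si](C)(C)C(C)(C)C)C=C2CC=C3O[Si](C)(C)C(C)(C)C | intermediate
9 | BCD tricycle: 16-methylene, 9(11)-en-12-one, 6-(tert-butyldimethylsilyloxy)-5-ene; C15 β on C8 | C=C1C[C@]23C[C@H]1C(=O)C=C2CC=C3O[Si](C)(C)C(C)(C)C | intermediate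
10 | BCD tricyclic enedione: 16-methylene, 9(11)-ene, 6,12-dione; C15 β on C8 | C=C1C[C@]23C[C@H]1C(=O)C=C2CCC3=O | intermediate
11 | BCD tricycle: 6-(trifluoromethanesulfonyloxy)-5-ene, 9(11)-en-12-one, 16-methylene | C=C1C[C@]23C[C@H]1C(=O)C=C2CC=C3OS(=O)(=O)C(F)(F)F | intermediate
12 | BCD tricycle: 9α-H (trans-fused B/C), 12-ketone, 6-triflyloxy-5-ene, 16-methylene | C=C1C[C@]23C[C@H]1C(=O)C[C@@H]2CC=C3OS(=O)(=O)C(F)(F)F | intermediate
13 | as 12 with 12β-OH (equatorial, syn to C16) in place of the ketone | C=C1C[C@]23C[C@H]1[C@H](O)C[C@@H]2CC=C3OS(=O)(=O)C(F)(F)F | intermediate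
14 | carbon monoxide | [C-]#[O+] | starting material
15 | 2-(trimethylsilyl)ethyl BCD-tricycle 5-ene-6-carboxylate (C7), 9α-H, 12β-OH, 16-methylene | C=C1C[C@]23C[C@H]1[C@H](O)C[C@@H]2CC=C3C(=O)OCC[Si](C)(C)C | intermediate
16 | as 15 with 12α-O-(4-nitrobenzoyl) (axial, anti to C16) | C=C1C[C@]23C[C@H]1[C@@H](OC(=O)c4ccc(cc4)[N+](=O)[O-])C[C@@H]2CC=C3C(=O)OCC[Si](C)(C)C | intermediate
17 | as 15 with 12α-OH (axial, anti to C16) | C=C1C[C@]23C[C@H]1[C@@H](O)C[C@@H]2CC=C3C(=O)OCC[Si](C)(C)C | intermediate
18 | as 17 with 12α-O-triethylsilyl | C=C1C[C@]23C[C@H]1[C@@H](O[Si](CC)(CC)CC)C[C@@H]2CC=C3C(=O)OCC[Si](C)(C)C | intermediate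
19 | 2,2,2-trifluoroethyl formate | O=COCC(F)(F)F | starting material
20 | as 18 with 10-(hydroxymethylene) (enol of the 10-formyl compound, E/Z mixture; lithium enolate in the flask) | C=C1C[C@]23C[C@H]1[C@@H](O[Si](CC)(CC)CC)C[C@@H]2C(=CO)C=C3C(=O)OCC[Si](C)(C)C | intermediate
21 | as 18 with 10α-OH and 10β-CHO (C1) | C=C1C[C@]23C[C@H]1[C@@H](O[Si](CC)(CC)CC)C[C@@H]2[C@@](C=O)(O)C=C3C(=O)OCC[Si](C)(C)C | intermediate
22 | 2,2,5,6-tetramethyl-4H-1,3-dioxin-4-one | CC1=C(C)C(=O)OC(C)(C)O1 | starting material
23 | 10α-O-(2-methyl-3-oxobutanoyl) ester of 21 (epimers at the acetoacetate α-carbon) | C=C1C[C@]23C[C@H]1[C@@H](O[Si](CC)(CC)CC)C[C@@H]2[C@@](C=O)(OC(=O)C(C)C(C)=O)C=C3C(=O)OCC[Si](C)(C)C | intermediate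
24 | Michael adduct: 19,10-γ-lactone cis-fused to ring B on the α face, C4 with methyl toward C6 and acetyl toward the 10β-formyl group, H-5β, C6 epimers | C=C1C[C@]23C[C@H]1[C@@H](O[Si](CC)(CC)CC)C[C@@H]2[C@@]2(C=O)OC(=O)[C@](C)(C(C)=O)[C@H]2C3C(=O)OCC[Si](C)(C)C | intermediate
25 | ketol: pentacyclic 1-hydroxy-3-ketone 19,10-lactone (C1 and C6 epimers), 12α-OSiEt3, silylethyl 7-ester | C=C1C[C@]23C[C@H]1[C@@H](O[Si](CC)(CC)CC)C[C@@H]2[C@]12OC(=O)[C@](C)(C(=O)CC1O)[C@H]2C3C(=O)OCC[Si](C)(C)C | intermediate
26 | protected enone: 1-en-3-one 19,10-lactone, 6β-CO2CH2CH2SiMe3 (H-6α), 12α-OSiEt3, 16-methylene | C=C1C[C@]23C[C@H]1[C@@H](O[Si](CC)(CC)CC)C[C@@H]2[C@]12OC(=O)[C@](C)(C(=O)C=C1)[C@H]2[C@@H]3C(=O)OCC[Si](C)(C)C | intermediate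
27 | 12α-hydroxy-3-oxo-1-ene 19,10-lactone 7-oic acid (9α-H, 16-methylene) | C=C1C[C@]23C[C@H]1[C@@H](O)C[C@@H]2[C@]12OC(=O)[C@](C)(C(=O)C=C1)[C@H]2[C@@H]3C(=O)O | intermediate
28 | as the target with 1β-(4,4,5,5-tetramethyl-1,3,2-dioxaborolan-2-yl) in place of 1β-OH | C=C1C[C@]23C[C@H]1[C@@H](O)C[C@@H]2[C@]12OC(=O)[C@](C)(C(=O)C[C@H]1B1OC(C)(C)C(C)(C)O1)[C@H]2[C@@H]3C(=O)O | intermediate
29 | CNP0259985.3: 1β,12α-dihydroxy-3-oxo-9α-H 19,10-lactone 7-oic acid, 16-methylene | C=C1C[C@]23C[C@H]1[C@@H](O)C[C@@H]2[C@]12OC(=O)[C@](C)(C(=O)C[C@H]1O)[C@H]2[C@@H]3C(=O)O | target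

**Totals**
Total steps: 15. Longest linear sequence: 15 steps (from 1; 2, 4, 14, 19 and 22 are purchased).

**Steps most likely to fail, with fallbacks**

Step 13 (the proposed new bicycloannulation; risks are α-ketol shift of 21 on heating, a stalled ketol and the C4/C6 equilibria). The fallback sets out from 23 and returns at 26, using known reactions one at a time. The thermal acylation is stopped before base is added and acetoacetate 23 is isolated. Cs2CO3 in MeCN at room temperature effects the ordinary intramolecular Michael addition of the β-keto ester, and keto aldehyde 24 is isolated (the C4 epimer with the acetyl group on the wrong side is separated and re-equilibrated with KOt-Bu). The methyl ketone is converted with Me3SiOTf/Et3N into trimethylsilyl enol ether F1, and ring A is closed by an intramolecular Mukaiyama aldol reaction (BF3·OEt2, CH2Cl2, −78 °C) to ketol 25. Mesylation (MsCl, Et3N) gives mesylate F2, and DBU in toluene at 60 °C eliminates it and equilibrates C6 to give 26.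

Step 5 (the C6 silyl enol ether of 8 could compete for the alkyne and give a bicyclo[2.2.1] by-product). The fallback sets out from 7 and returns at 10. The saturated C6 ketone is protected selectively (2-ethyl-2-methyl-1,3-dioxolane, ethylene glycol, TsOH cat., rt) to give monoketal F3. LiN(SiMe3)2/t-BuMe2SiCl then gives the single cross-conjugated dienol silyl ether F4, and the same Ph3PAuCl/AgBF4 cyclisation gives tricyclic enone ketal F5. Aqueous HCl in acetone removes the ketal and gives 10.

Step 12 (α- versus γ-formylation of the dienolate, and α-ketol shift of the lithium alkoxide of 21). The fallback sets out from 18 and returns at 21. LiN(i-Pr)2/DMPU then Me3SiCl gives silyl ketene acetal F6. Chloromethylene-dimethyliminium chloride (from DMF and oxalyl chloride) with pyridine formylates the γ-carbon in a vinylogous Vilsmeier reaction to give dimethylaminomethylene enoate F7. Mild aqueous acid hydrolysis gives 20, now isolated, and dimethyldioxirane in acetone at −78 °C hydroxylates C10 of the enol from the α face under neutral conditions to give 21.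

**Further compounds**
F1 | step 13 | trimethylsilyl enol ether of the methyl ketone of 24 | C=C1C[C@]23C[C@H]1[C@@H](O[Si](CC)(CC)CC)C[C@@H]2[C@@]2(C=O)OC(=O)[C@](C)(C(=C)O[Si](C)(C)C)[C@H]2C3C(=O)OCC[Si](C)(C)C
F2 | step 13 | 1-O-methanesulfonate of ketol 25 | C=C1C[C@]23C[C@H]1[C@@H](O[Si](CC)(CC)CC)C[C@@H]2[C@]12OC(=O)[C@](C)(C(=O)CC1OS(C)(=O)=O)[C@H]2C3C(=O)OCC[Si](C)(C)C
F3 | step 5 | C6 ethylene ketal of 7 | C#CC[C@]23CCC(=O)C=C2CCC31OCCO1
F4 | step 5 | cross-conjugated tert-butyldimethylsilyl dienol ether of F3 | C#CC[C@]23CC=C(O[Si](C)(C)C(C)(C)C)C=C2CCC31OCCO1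
F5 | step 5 | C6 ethylene ketal of 10 | C=C1C[C@]23C[C@H]1C(=O)C=C2CCC31OCCO1
F6 | step 12 | trimethylsilyl ketene acetal (γ-deprotonated dienolate) of 18 | C=C1C[C@]23C[C@H]1[C@@H](O[Si](CC)(CC)CC)C[C@@H]2C=CC3=C(OCC[Si](C)(C)C)O[Si](C)(C)C
F7 | step 12 | 10-(dimethylaminomethylene) derivative of 18 | C=C1C[C@]23C[C@H]1[C@@H](O[Si](CC)(CC)CC)C[C@@H]2C(=CN(C)C)C=C3C(=O)OCC[Si](C)(C)C
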